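The east run at 90 °C showed 1.9 % of target at 5.00 h, while the south and south-west runs at 65 °C stayed at the size of the scatter out to 40.0 h. A rate constant climbs steeply with temperature, so I stopped counting hours as equal and asked what an hour in each flask was worth.

| flask | starting material | coupling partner | temperature | remark | time |
|---|---|---|---|---|---|
| south | 0.025 M | 0.125 M | 65 °C | run made earlier |  |
| east | 0.10 M | 0.125 M | 90 °C | run made earlier |  |
| south-west | 0.050 M | 0.19 M | 65 °C | run made earlier |  |
| Thursday's | 0.050 M | 0.125 M | 110 °C |  | 5.0 h |
| Saturday's | 0.050 M | 0.125 M |  | at 70 °C until 2.5 h, from then on at 110 °C | 5.0 h |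
| Sunday's | 0.050 M | 0.125 M | 70 °C |  | 5.0 h |
| Friday's | 0.050 M | 0.125 M | 90 °C |  | 5.0 h |

- south (time / h: target / %): 3.00: 0.5; 10.0: 0; 20.0: 0; 30.0: 0.4; 40.0: 0
- east (time / h: target / %): 0.833: 0; 2.00: 0.5; 2.50: 0.6; 5.00: 1.9; 10.0: 4.5
- south-west (time / h: target / %): 8.00: 0; 15.0: 0.6; 25.0: 0; 30.0: 0.8; 40.0: 0.5

(standard deviation of a reading: 0.5 percentage points)

- on the list of suspects stand: starting material <-> tautomer; starting material + coupling partner <-> isomer of the product; coupling partner + tautomer -> target; coupling partner <-> dormant form

* the flask that comes out highest in amount of target, in percent of the starting material charged, or "all alike" when all lie within 1.5 percentage points (Thursday's / Saturday's / Sunday's / Friday's / all alike)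
* target at the end, in percent of the starting material charged, Thursday's
* target at the end, in percent of the starting material charged, Saturday's
* target at the end, in percent of the starting material charged, Sunday's
* target at the end, in percent of the starting material charged, Friday's

I took target per hour from the east run at 5.00 h, and for the two cool runs the sum of their readings over the sum of their times, treating percent of charge as comparable across charges. The ratio of these, which I call w, came to 30.0. It is a reading, and a loose one: the highest cool reading was 0.8 %, against a scatter of 0.5 percentage points.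

Saturday's flask spent 2.5 h at 70 °C and the rest at 110 °C. The step from 70 °C up to 110 °C is wider than the step from 65 °C up to 90 °C, so pricing a cool hour at one part in w of a hot hour was generous. Saturday's flask then counted H = 2.58 h, the sum of its hours at the top temperature and its cool hours divided by w; I call H its hot hours. A looser w barely moves H, because the cool term is far smaller than the hot one.

Thursday's flask counted 5.0 h of hot hours, more than Saturday's, so I expected it higher, with Saturday's at 51.7 % of Thursday's target. A lag could lower that share: the east run's reading at 5.00 h was 42.2 % of its reading at 10.0 h.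

The forecast named Thursday's highest, with 16 % for Thursday's, 8 % for Saturday's, 0.1 % for Sunday's and 1.8 % for Friday's, holding that “Saturday's gets essentially only its 2.5 h at 110 °C”.

The simulation gave Thursday's as highest, with 13.3 % there, 6.84 % for Saturday's, 0.0365 % for Sunday's and 1.54 % for Friday's, on this scheme:

    starting material ⇌ tautomer (K = 0.400, k = 9.60 × 10⁻⁵ s⁻¹, Ea = 113 kJ mol⁻¹, ΔH = −26.0 kJ mol⁻¹)
    starting material + coupling partner ⇌ isomer of the product (K = 120 M⁻¹, k = 2.00 × 10⁻⁴ M⁻¹ s⁻¹, Ea = 88.0 kJ mol⁻¹, ΔH = −49.0 kJ mol⁻¹)
    coupling partner + tautomer → target (k = 4.80 × 10⁻⁴ M⁻¹ s⁻¹, Ea = 100 kJ mol⁻¹)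
    coupling partner ⇌ dormant form (K = 0.460, k = 6.50 × 10⁻⁵ s⁻¹, Ea = 110 kJ mol⁻¹, ΔH = −68.0 kJ mol⁻¹)
    (constants at 110 °C)

Saturday's target was 51.4 % of Thursday's, against the 51.7 % that the hot hours gave. Saturday's flask held 0.00937 % of target at its change of temperature and 6.84 % at the end, while Thursday's flask held 6.77 % at 2.50 h. Saturday's target per hot hour, taken over its 2.58 h, applied to Thursday's flask read at 80 min, gives 3.53 %; that neighbour held 3.10 %.

The readings are calculated for substances that don't exist; the scatter is artificial.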